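## Numbering

**Atoms (target numbering, used for all cyclohexene compounds):** C1 is the alkene carbon that carries C7, C2 to C5 are the four oxygenated sp3 carbons, C6 is the alkene CH, C7 is the exocyclic CH2. For the inositol-derived compounds 1, 3, 5, 6 and 7 inositol numbering is also used: inositol C4, C5, C6, C1, C2, C3 become C1, C2, C3, C4, C5, C6.

**Compounds:** 1 D-chiro-inositol; 2 2,2-dimethoxypropane; 3 diacetonide diol; 4 benzoyl chloride; 5 monobenzoate; 6 ketone; 7 exocyclic methylene benzoate (key-step precursor); 8 rearranged C7 benzoate (key-step product); 9 tetrol; 10 3,4-bis-acetal diol; 11 its 5-O-methyl ether; 12 triol; 13 target.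

## Analysis of the target

Target 13 is one carbocycle, a cyclohexene whose trisubstituted C1=C6 alkene carries the benzoyloxymethyl carbon C7 on C1. The four stereocentres C2 to C5 are contiguous and all R. O2 and O3 are cis, O3 and O4 trans, O4 and O5 cis, so O2/O3 lie on one face and O4/O5 on the other. The four ring oxygens are all substituted differently: free hydroxyl on C2, benzoate on C3, free hydroxyl on C4, methyl ether on C5. The sensitive points are the two benzoates next to free hydroxyls (acyl migration from O7 to O2 and from O3 to O2 or O4), the three allylic C–O bonds at C2, C5 and C7, and the ease with which loss of two oxygen substituents would aromatise the ring. The skeleton and the stereocentres are therefore not the real difficulty. The difficulty is to place four different substituents on a tetrol whose two halves are almost related by symmetry, and to put the alkene and C7 in the right place. The plan rests on two features. First, C2 to C5 reproduce the cis, trans, cis oxygen array C5, C6, C1, C2 of D-chiro-inositol 1, whose twofold axis relates the two halves. Second, the C7 benzoate is an allylic ester 1,3-related to C6, so it can arrive from a C6 benzoate by an allylic ester transposition across an exocyclic C1=C7 alkene.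

## Retrosynthetic reasoning

**13 to 12 and 4.** The O3–acyl bond is cut last. A benzoate on O3 sits between two free hydroxyls and would migrate under the basic or hot conditions of earlier steps. In 12 the methyl ether has removed O5 from play, so O2/O3 is the only cis-diol left, and O3 is the one oxygen that is both equatorial and part of that cis-diol. A tin-mediated acylation picks exactly such an oxygen. An orthoester detour over O2/O3 was considered and dropped, because its hydrolysis would be expected to leave the ester on the pseudoaxial oxygen O2.

**12 to 11 to 10.** The O5–CH3 bond is cut next. Direct methylation of a tetrol such as 9 would have to choose among four hydroxyls, and a tin acetal would favour the equatorial O3 or O4, not O5. The trans-diequatorial pair O3/O4 is therefore first tied into a six-membered bis-acetal (10), which only such a pair forms well. What remains is a choice between two allylic, pseudoaxial hydroxyls: O5 beside the alkene CH and O2 beside the branched alkene carbon C1. The forward methylation must be non-basic, so that the C7 benzoate cannot shift to O2, and must use this steric difference. This is the one place where the near-symmetry of the two halves is broken by the C1 branch alone.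

**10 to 9 to 8.** The bis-acetal is cut back to tetrol 9, and 9 to the diacetonide 8. The acetonides are the right protection up to the key step because they come in one step from 1 and leave exactly the trans-diol free; they are exchanged afterwards for the group that bridges the trans pair.

**8 to 7 (key disconnection).** The C7–O bond is cut and the alkene is moved from C1=C6 back to C1=C7, with the benzoate returned to C6. Nothing else in the molecule is an allylic ester, so the transposition has one possible course. It is driven forward by the gain of a trisubstituted ring alkene and a primary ester. It needs no stereocontrol, because the C6 centre is destroyed and C2 to C5 are spectators.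

**7 to 6.** The C1=C7 bond is cut to ketone 6. The ketone has a benzoate on one α-carbon and an acetal oxygen on the next carbon, so a basic ylide would invite enolisation and β-elimination. A non-basic titanium methylidene transfer is planned instead.

**6 to 5 to 3 and 4.** The ketone comes from alcohol 5 by a neutral oxidation, and 5 from diol 3 by monobenzoylation. The two hydroxyls of 3 are exchanged by the twofold axis, so there is no regiochemical choice in either step. The benzoate introduced here is the one that ends on C7 in 13.

**3 to 1 and 2.** The two acetonides are cut to give 1. All four stereocentres of 13 are bought with 1.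

## Alternatives that were turned down

**Alternative 1:** furan Diels–Alder.
- **Disconnection:** C2–C3 and C4–C5. C2, C1, C6, C5 and C7 come from the silyl ether A1 of furan-3-ylmethanol; C3 and C4 come from 2-bromoacrolein A2.
- **Forward key step:** an enantioselective Lewis-acid-catalysed Diels–Alder reaction gives the 7-oxabicyclo[2.2.1]heptene A3. Its oxygen bridge spans C2 and C5, the C1=C6 alkene and C7 are in place, C4 carries bromine and formyl, and C3 is a methylene.
- **For it:** all seven carbons are joined in one catalytic asymmetric step from achiral materials. The rigid bicycle gives the right facial bias later: exo oxygenation at C3 (cis to the bridge oxygen), exo hydride delivery to a C4 ketone (O4 trans to O3), and opening of the allylic C5–O bridge bond with inversion by a methoxy nucleophile (O5 cis to O4). The four oxygens arrive one at a time and are distinct from the start. On this point the alternative is stronger than the chosen route, which must tell O5 from O2 by a steric difference in step 8.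
- **Against it:** furans are reluctant, reversible dienes, and a 3-substituted furan must also control the orientation that gives A3. The cycloaddition sets only the two bridgehead centres. The bromo-formyl carbon must be degraded to a ketone, C3 must be oxidised, and the bridge must be opened at an allylic centre where ionisation could erode the inversion.
- **Comparison:** this is a long chain of oxidation-state changes, each with its own selectivity question. The chosen route buys C2 to C5 in 1 and uses its key step only to move an alkene and an ester.

**Alternative 2:** pyrone cycloaddition.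
- **Disconnection:** C1–C2 and C3–C4. C2 and C3 with their cis-diol come from 2,2-dimethyl-1,3-dioxole A5. C1, C6, C5, C4 and C7 come from methyl 2-oxo-2H-pyran-3-carboxylate A4, whose ring oxygen becomes O4 and whose lactone carbonyl is a bridge to be discarded.
- **Forward key step:** an endo-selective, copper-Lewis-acid-catalysed Diels–Alder reaction gives the bridged lactone A6, with C2, C3, C4 and a quaternary C1 set together.
- **For it:** three of the four oxygens and their relative configuration arise in one step. The cis-diol is already an acetonide, O4 is unique as the lactone oxygen, and C7 is present as an ester. Here too O4 is distinguished from O2/O3 from the start, which the chosen route achieves only late.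
- **Against it:** A6 has its alkene at C5=C6, no oxygen on C5 and one carbon too many on C1. After lactone opening and decarboxylation the alkene must be moved to C1=C6 while an oxygen is introduced on C5 cis to O4, so the fourth stereocentre is made late, by a transposition. Bridged pyrone adducts tend to lose the bridge by cycloreversion to dienes that aromatise easily with this oxygen pattern. Enantiocontrol rests on the catalyst, and the ester must still be reduced.
- **Comparison:** the chosen route reaches its key intermediate 7 in four steps and has no stereocentre to create.

**Alternative 3:** intramolecular Morita–Baylis–Hillman reaction.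
- **Disconnection:** the C1–C2 bond. The open-chain enoate aldehyde A8 has C2 as the aldehyde carbon; C3 to C5 are C2 to C4 of D-arabinose A7, with O3/O4 as a trans acetonide and O5 already methylated; C6=C1–C7 is an acrylate unit attached by olefination.
- **Forward key step:** a trialkylphosphine adds to C6, the enolate attacks the aldehyde, and loss of the phosphine gives cyclohexene A9 with the C1=C6 alkene, the C7 ester and a new carbinol on C2.
- **For it:** the methyl ether is placed on an open-chain sugar hydroxyl without ambiguity, and O2, O3/O4 and O5 are all distinct in A9. On the differentiation of the oxygens this alternative is clearly stronger than the chosen route. Three stereocentres come from the sugar.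
- **Against it:** C2 is a new stereocentre formed in an aldol-type ring closure next to an α-alkoxy aldehyde and must come out cis to O3, with no reliable control element. The aldehyde α-centre C3 can epimerise under the zwitterionic conditions. The phosphonium enolate carries a γ-methoxy group that can be lost to a dienoate. The ring must close around a trans-fused dioxolane. The sugar needs several protection and chain-extension steps first.
- **Comparison:** the key step of the chosen route creates no stereocentre and so has no diastereoselectivity to fail. It pays for this with the late O5/O2 differentiation.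

Key step: step 5

**Assumption (chemistry):** the cyclohexene intermediates are taken to sit in the half-chair with O3 and O4 equatorial and the allylic O2 and O5 pseudoaxial; the regiochemical arguments of steps 7, 8 and 10 rest on this.

## Route

Step 1
Reactants: 1 D-chiro-inositol; 2 2,2-dimethoxypropane
Product: 3 1,2:5,6-di-O-isopropylidene-D-chiro-inositol
Conditions: 2 (2.5 equiv), TsOH·H2O (cat.), DMF, 50 °C; then Et3N
Reagents that add atoms: none
Why: Acid-catalysed transketalisation under thermodynamic control: each cis-diol (O1/O2 and O5/O6) closes an unstrained cis-fused dioxolane, while the trans-3,4-diol would need a strained trans-fused one and stays free; a third acetonide, should it form there, is the first to open again on brief mild acid methanolysis. No stereocentre is touched, and the twofold axis of 1 allows only one such diacetonide.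

Step 2
Reactants: 3 1,2:5,6-di-O-isopropylidene-D-chiro-inositol; 4 benzoyl chloride
Product: 5 3-O-benzoyl-1,2:5,6-di-O-isopropylidene-D-chiro-inositol
Conditions: 4 (1.0 equiv, slow addition), pyridine, CH2Cl2, −30 → 0 °C
Reagents that add atoms: none
Why: Acylation of an alcohol with an acid chloride in pyridine; the two hydroxyls of 3 are exchanged by the twofold axis, so either gives the same monoester and there is no regiochemical question. The first benzoate crowds its neighbour and slows the second acylation; recovered 3 and any dibenzoate (returned to 3 by methanolysis) are recycled.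

Step 3
Reactants: 5 3-O-benzoyl-1,2:5,6-di-O-isopropylidene-D-chiro-inositol
Product: 6 the C4 ketone (4-ulose) of 5, 3-O-benzoyl-1,2:5,6-di-O-isopropylidene-D-chiro-inos-4-ulose
Conditions: Dess–Martin periodinane, NaHCO3, CH2Cl2, 0 °C → rt
Reagents that add atoms: none
Why: Dess–Martin oxidation of the remaining secondary alcohol under buffered, non-basic conditions, chosen because 6 is an α-acyloxy, β-alkoxy ketone that would enolise and eliminate with amine bases. The C2 centre beside the ketone (target numbering) is held by its cis-fused dioxolane, and the C6 centre, even if it epimerised, is erased in step 5.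

Step 4
Reactants: 6 3-O-benzoyl-1,2:5,6-di-O-isopropylidene-D-chiro-inos-4-ulose
Product: 7 3-O-benzoyl-4-deoxy-1,2:5,6-di-O-isopropylidene-4-methylidene-D-chiro-inositol (target numbering: exocyclic C1=C7 alkene, benzoate on C6)
Conditions: Cp2Ti(μ-Cl)(μ-CH2)AlMe2 (Tebbe reagent, 1.2 equiv), pyridine (cat.), THF/toluene, −40 → 0 °C; aq. NaOH quench
Reagents that add atoms: Tebbe reagent Cp2Ti(μ-Cl)(μ-CH2)AlMe2, C[Al-]1(C)C[Ti](C2C=CC=C2)(C2C=CC=C2)[Cl+]1
Why: Tebbe methylenation: the titanium methylidene adds to the ketone by [2+2] cycloaddition and the oxatitanacyclobutane collapses to the alkene. The reagent is not basic, so the ketone is not enolised towards C6 (no loss of the C5 oxygen, no acyl transfer), and at low temperature a ketone reacts well before a benzoate ester. No stereocentre is formed.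

Step 5
Reactants: 7 3-O-benzoyl-4-deoxy-1,2:5,6-di-O-isopropylidene-4-methylidene-D-chiro-inositol
Product: 8 C7 benzoate of the 2,3:4,5-di-O-isopropylidene derivative of 1-(hydroxymethyl)cyclohex-1(6)-ene-2,3,4,5-tetrol (configuration at C2 to C5 as in 13)
Conditions: PdCl2(MeCN)2 (10 mol %), dry THF, rt → 45 °C
Reagents that add atoms: none
Why: Divalent palladium coordinates the exocyclic C1=C7 alkene and the benzoate carbonyl oxygen adds to C7 anti to the metal, giving a 2-phenyl-1,3-dioxan-2-ylium ion with a C1–Pd bond; anti deoxypalladation then breaks the C6–O bond, frees the catalyst and leaves the alkene at C1=C6. The closest known reaction type is the divalent-palladium-catalysed [3,3] (1,3-acyloxy) rearrangement of allylic acetates and benzoates. No ring is closed in the product: the six-membered dioxanylium ring forms by 6-endo attack of the carbonyl oxygen on the activated alkene and opens again in the same catalytic cycle. No stereocentre is created; C6 is destroyed, and C2 to C5 are untouched because their C–O bonds are acetal bonds that are never broken. The step needs positional selectivity only, and that is thermodynamic: a trisubstituted ring alkene with a primary ester is favoured over a 1,1-disubstituted exocyclic alkene with a secondary ester. The benzoate is the only carbonyl group within reach of the alkene; the allylic acetal oxygen on C2 has no carbonyl and cannot migrate. The reacting conformer must hold the C6–O bond axial, roughly perpendicular to the alkene plane, which A(1,3) strain between an equatorial C6 benzoate and the methylene hydrogen already favours and which the two cis-fused dioxolanes allow.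

Step 6
Reactants: 8 C7 benzoate of the 2,3:4,5-diacetonide
Product: 9 [(2,3,4,5-tetrahydroxy)cyclohex-1(6)-en-1-yl]methyl benzoate (O2/O3 cis, O3/O4 trans, O4/O5 cis, as in 13)
Conditions: TFA/H2O (9:1), 0 °C → rt; co-evaporation with toluene
Reagents that add atoms: none
Why: Aqueous acid hydrolysis of both cis-fused isopropylidene acetals; only acetal C–O bonds are broken, so C2 to C5 keep their configuration, and the primary allylic benzoate is stable to these conditions at or below room temperature.

Step 7
Reactants: 9 the 7-O-benzoyl tetrol
Product: 10 3,4-O-(2,3-dimethoxybutane-2,3-diyl) derivative of 9 (trans-fused 1,4-dioxane, both methoxy groups axial; O2-H and O5-H free)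
Conditions: butane-2,3-dione (1.2 equiv), HC(OMe)3, CSA (cat.), MeOH, 50 °C; Et3N quench
Reagents that add atoms: butane-2,3-dione, CC(=O)C(C)=O; trimethyl orthoformate, COC(OC)OC; methanol, CO
Why: Butane-2,3-diacetal formation under equilibrating conditions: only the trans-diequatorial pair O3/O4 can close the trans-fused 1,4-dioxane with both methoxy groups axial (two anomeric effects) and both methyl groups equatorial, whereas the cis pairs O2/O3 and O4/O5 would give less stable cis-fused rings; the two new acetal centres are set by this anomeric preference. The aryl ester exchanges with methanol far more slowly than acetals equilibrate, so the C7 benzoate should survive a short reaction.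

Step 8
Reactants: 10 the 3,4-bis-acetal diol
Product: 11 5-O-methyl ether of 10
Conditions: MeOTf (1.05 equiv), 2,6-di-tert-butyl-4-methylpyridine, CH2Cl2, −20 → 0 °C
Reagents that add atoms: methyl trifluoromethanesulfonate, COS(=O)(=O)C(F)(F)F
Why: O-Methylation of a neutral alcohol with methyl triflate and a hindered, non-nucleophilic pyridine base; both free hydroxyls are allylic and pseudoaxial, but O2 is flanked by the branched alkene carbon C1 with its benzoyloxymethyl group while O5 is flanked by the alkene CH, so the less hindered O5 should react first with one equivalent at low temperature. No alkoxide is formed, so the C7 benzoate has no chance to shift to O2; the regioisomer and the bis-ether are expected as minor, separable products.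

Step 9
Reactants: 11 the 5-O-methyl 3,4-bis-acetal
Product: 12 [(2,3,4-trihydroxy-5-methoxy)cyclohex-1(6)-en-1-yl]methyl benzoate (configuration as in 13)
Conditions: TFA/H2O (9:1), 0 °C → rt
Reagents that add atoms: none
Why: Acid hydrolysis of the bis-acetal frees O3 and O4; the methyl ether and the benzoate are inert, and no C–O bond at a ring stereocentre is broken.

Step 10
Reactants: 12 the 7-O-benzoyl-5-O-methyl triol; 4 benzoyl chloride
Product: 13 [(3R,4R,5R,6R)-5-(benzoyloxy)-4,6-dihydroxy-3-methoxycyclohex-1-en-1-yl]methyl benzoate (the target; in target numbering 3,7-di-O-benzoyl-5-O-methyl)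
Conditions: 4 (1.1 equiv), Me2SnCl2 (5 mol %), i-Pr2NEt, THF, 0 °C → rt; dilute acid quench
Reagents that add atoms: none
Why: Tin-catalysed regioselective monoacylation: Me2SnCl2 chelates a 1,2-diol of 12 and the amine base turns it into a stannylene-type alkoxide that is acylated by 4. O2/O3 is the only cis-diol left (O5 is capped), and in such a pair the equatorial oxygen, here O3, is acylated, as in 3-O-acylation of galacto- and manno-configured pyranosides. O2 is pseudoaxial and crowded by C1, O4 has no cis partner, and a short reaction with a hindered amine and an acidic quench limits acyl migration.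

## Compound list

1 | D-chiro-inositol | O[C@@H]1[C@H](O)[C@@H](O)[C@H](O)[C@@H](O)[C@H]1O | starting material
2 | 2,2-dimethoxypropane | COC(C)(C)OC | starting material
3 | 1,2:5,6-di-O-isopropylidene-D-chiro-inositol | O[C@@H]1[C@H]2OC(C)(C)O[C@H]2[C@@H]3OC(C)(C)O[C@@H]3[C@H]1O | intermediate
4 | benzoyl chloride | O=C(Cl)c1ccccc1 | starting material
5 | 3-O-benzoyl-1,2:5,6-di-O-isopropylidene-D-chiro-inositol | O[C@@H]1[C@H]2OC(C)(C)O[C@H]2[C@@H]3OC(C)(C)O[C@@H]3[C@H]1OC(=O)c1ccccc1 | intermediate
6 | 3-O-benzoyl-1,2:5,6-di-O-isopropylidene-D-chiro-inos-4-ulose | O=C1[C@H]2OC(C)(C)O[C@H]2[C@@H]3OC(C)(C)O[C@@H]3[C@H]1OC(=O)c1ccccc1 | intermediate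
7 | 3-O-benzoyl-4-deoxy-1,2:5,6-di-O-isopropylidene-4-methylidene-D-chiro-inositol | C=C1[C@H]2OC(C)(C)O[C@H]2[C@@H]3OC(C)(C)O[C@@H]3[C@H]1OC(=O)c1ccccc1 | intermediate
8 | C7 benzoate of 2,3:4,5-di-O-isopropylidene-1-(hydroxymethyl)cyclohex-1(6)-ene-2,3,4,5-tetrol | C1=C(COC(=O)c2ccccc2)[C@H]2OC(C)(C)O[C@H]2[C@@H]2OC(C)(C)O[C@H]12 | intermediate
9 | [(2,3,4,5-tetrahydroxy)cyclohex-1(6)-en-1-yl]methyl benzoate, configuration as in 13 | C1=C(COC(=O)c2ccccc2)[C@@H](O)[C@@H](O)[C@H](O)[C@@H]1O | intermediate
10 | 3,4-O-(2,3-dimethoxybutane-2,3-diyl) derivative of 9 | C1=C(COC(=O)c2ccccc2)[C@@H](O)[C@H]2O[C@](C)(OC)[C@@](C)(OC)O[C@@H]2[C@@H]1O | intermediate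
11 | 5-O-methyl ether of 10 | C1=C(COC(=O)c2ccccc2)[C@@H](O)[C@H]2O[C@](C)(OC)[C@@](C)(OC)O[C@@H]2[C@@H]1OC | intermediate
12 | [(2,3,4-trihydroxy-5-methoxy)cyclohex-1(6)-en-1-yl]methyl benzoate, configuration as in 13 | CO[C@@H]1C=C(COC(=O)c2ccccc2)[C@@H](O)[C@@H](O)[C@@H]1O | intermediate
13 | [(3R,4R,5R,6R)-5-(benzoyloxy)-4,6-dihydroxy-3-methoxycyclohex-1-en-1-yl]methyl benzoate | CO[C@@H]1C=C(COC(=O)c2ccccc2)[C@@H](O)[C@@H](OC(=O)c2ccccc2)[C@@H]1O | target

## Step count and least certain steps

Total step count: 10. Longest linear sequence: 10 steps, from 1 to 13.

**Step 5 (key step).** The oxypalladation must leave the metal on the fully substituted C1, and attack of the carbonyl oxygen on the terminal carbon of a 1,1-disubstituted alkene runs against the usual preference of a coordinated alkene. Turnover may therefore be slow, and during a long reaction the Lewis-acidic palladium salt may strip an acetonide or be reduced to metal before equilibrium is reached. Fallback: from 7, methanolysis of the benzoate (K2CO3, MeOH) would give the allylic alcohol 4-deoxy-1,2:5,6-di-O-isopropylidene-4-methylidene-D-chiro-inositol F1. A catalytic amount of Ph3SiOReO3 in ether at low temperature would then move the hydroxyl from C6 to C7 through the allyl perrhenate, with the same thermodynamic drive, to give the primary allylic alcohol 2,3:4,5-di-O-isopropylidene-1-(hydroxymethyl)cyclohex-1(6)-ene-2,3,4,5-tetrol F2. Benzoylation with 4 in pyridine returns to the route at 8.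

**Step 8.** Loss of site selectivity is the likely failure. O2 and O5 are both allylic and pseudoaxial and differ only in the neighbour on the alkene carbon, so the methyl group may be delivered to both oxygens and over-methylation may follow. Fallback: from 10, methanolysis (K2CO3, MeOH) would give the triol 3,4-O-(2,3-dimethoxybutane-2,3-diyl)-1-(hydroxymethyl)cyclohex-1(6)-ene-2,3,4,5-tetrol F3. Only O2 and O7 of this triol can close a cyclic acetal, so 2,2-dimethoxypropane with pyridinium tosylate would give the 2,7-O-isopropylidene acetal F4 (a 5-alkylidene-1,3-dioxane) and leave O5 as the only hydroxyl. NaH and MeI would give the 5-O-methyl ether F5, aqueous TFA would remove both acetals to give the 5-O-methyl tetrol 1-(hydroxymethyl)-5-methoxycyclohex-1(6)-ene-2,3,4-triol F6, and one equivalent of 4 with collidine at −40 °C would benzoylate the primary allylic hydroxyl, returning to the route at 12.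

**Step 10.** Acylation at the other equatorial oxygen O4, or base-induced migration of the new ester from O3 to O2 or O4 once formed, would erode the regiochemistry. Fallback: from 12, 2,2-dimethoxypropane and pyridinium tosylate would protect the only cis-diol as the 2,3-O-isopropylidene derivative F7. TIPSOTf and 2,6-lutidine would silylate the one free hydroxyl to give the 4-O-triisopropylsilyl ether F8, and aqueous TFA would free the 2,3-diol F9. Benzoylation with 4 in pyridine at −40 °C, where only the equatorial O3 and the crowded pseudoaxial O2 compete, would give the 3-O-benzoyl-4-O-triisopropylsilyl compound F10. HF·pyridine returns to the route at 13.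

**Step 4.** Methylenation of the benzoate carbonyl as the ketone is consumed, or opening of a dioxolane by the Lewis-acidic aluminium component, would lower the yield; a more basic reagent would instead cause enolisation towards C6 and loss of the C5 acetal oxygen. Fallback: from 3, one equivalent of TBSCl with imidazole would give the mono-silyl ether 3-O-(tert-butyldimethylsilyl)-1,2:5,6-di-O-isopropylidene-D-chiro-inositol F11. Dess–Martin oxidation would give the silyloxy ketone F12, which tolerates a Wittig methylenation (methyltriphenylphosphonium bromide, KOtBu, THF) to the exocyclic alkene F13. TBAF would free the allylic alcohol that is F1 of the fallback for step 5, and benzoylation with 4 in pyridine returns to the route at 7.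

## Further compounds

F1 | step 5 | 4-deoxy-1,2:5,6-di-O-isopropylidene-4-methylidene-D-chiro-inositol | C=C1[C@H]2OC(C)(C)O[C@H]2[C@@H]3OC(C)(C)O[C@@H]3[C@H]1O
F2 | step 5 | 2,3:4,5-di-O-isopropylidene-1-(hydroxymethyl)cyclohex-1(6)-ene-2,3,4,5-tetrol | C1=C(CO)[C@H]2OC(C)(C)O[C@H]2[C@@H]2OC(C)(C)O[C@H]12
F3 | step 8 | 3,4-O-(2,3-dimethoxybutane-2,3-diyl)-1-(hydroxymethyl)cyclohex-1(6)-ene-2,3,4,5-tetrol | C1=C(CO)[C@@H](O)[C@H]2O[C@](C)(OC)[C@@](C)(OC)O[C@@H]2[C@@H]1O
F4 | step 8 | 2,7-O-isopropylidene acetal of F3 | C1=C2COC(C)(C)O[C@H]2[C@H]3O[C@](C)(OC)[C@@](C)(OC)O[C@@H]3[C@@H]1O
F5 | step 8 | 5-O-methyl ether of F4 | C1=C2COC(C)(C)O[C@H]2[C@H]3O[C@](C)(OC)[C@@](C)(OC)O[C@@H]3[C@@H]1OC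
F6 | step 8 | 1-(hydroxymethyl)-5-methoxycyclohex-1(6)-ene-2,3,4-triol, configuration as in 13 | CO[C@@H]1C=C(CO)[C@@H](O)[C@@H](O)[C@@H]1O
F7 | step 10 | 2,3-O-isopropylidene derivative of 12 | CO[C@@H]1C=C(COC(=O)c2ccccc2)[C@H]2OC(C)(C)O[C@H]2[C@@H]1O
F8 | step 10 | 4-O-triisopropylsilyl ether of F7 | CO[C@@H]1C=C(COC(=O)c2ccccc2)[C@H]2OC(C)(C)O[C@H]2[C@@H]1O[Si](C(C)C)(C(C)C)C(C)C
F9 | step 10 | 4-O-triisopropylsilyl ether of 12 | CO[C@@H]1C=C(COC(=O)c2ccccc2)[C@@H](O)[C@@H](O)[C@@H]1O[Si](C(C)C)(C(C)C)C(C)C
F10 | step 10 | 4-O-triisopropylsilyl ether of 13 | CO[C@@H]1C=C(COC(=O)c2ccccc2)[C@@H](O)[C@@H](OC(=O)c2ccccc2)[C@@H]1O[Si](C(C)C)(C(C)C)C(C)C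
F11 | step 4 | 3-O-(tert-butyldimethylsilyl)-1,2:5,6-di-O-isopropylidene-D-chiro-inositol | O[C@@H]1[C@H]2OC(C)(C)O[C@H]2[C@@H]3OC(C)(C)O[C@@H]3[C@H]1O[Si](C)(C)C(C)(C)C
F12 | step 4 | 3-O-(tert-butyldimethylsilyl)-1,2:5,6-di-O-isopropylidene-D-chiro-inos-4-ulose | O=C1[C@H]2OC(C)(C)O[C@H]2[C@@H]3OC(C)(C)O[C@@H]3[C@H]1O[Si](C)(C)C(C)(C)C
F13 | step 4 | 3-O-(tert-butyldimethylsilyl)-4-deoxy-1,2:5,6-di-O-isopropylidene-4-methylidene-D-chiro-inositol | C=C1[C@H]2OC(C)(C)O[C@H]2[C@@H]3OC(C)(C)O[C@@H]3[C@H]1O[Si](C)(C)C(C)(C)C
A1 | alternative 1 | tert-butyl(furan-3-ylmethoxy)dimethylsilane | CC(C)(C)[Si](C)(C)OCc1ccoc1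
A2 | alternative 1 | 2-bromoacrolein | C=C(Br)C=O
A3 | alternative 1 | 2-bromo-5-[(tert-butyldimethylsilyloxy)methyl]-7-oxabicyclo[2.2.1]hept-5-ene-2-carbaldehyde, exo-formyl adduct | C1=C(CO[Si](C)(C)C(C)(C)C)[C@@H]2C[C@@](Br)(C=O)[C@H]1O2
A4 | alternative 2 | methyl 2-oxo-2H-pyran-3-carboxylate | COC(=O)C1=CC=COC1=O
A5 | alternative 2 | 2,2-dimethyl-1,3-dioxole | CC1(C)OC=CO1
A6 | alternative 2 | endo cycloadduct, bridged lactone methyl ester acetonide | COC(=O)[C@]12[C@H]3OC(C)(C)O[C@H]3[C@H](OC1=O)C=C2
A7 | alternative 3 | D-arabinose (open-chain form) | O=C[C@@H](O)[C@H](O)[C@H](O)CO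
A8 | alternative 3 | methyl (E)-5,6-dideoxy-2,3-O-isopropylidene-4-O-methyl-aldehydo-D-arabino-hept-5-enuronate | O=C[C@H]1OC(C)(C)O[C@@H]1[C@H](OC)/C=C/C(=O)OC
A9 | alternative 3 | methyl 6-hydroxy-4,5-(isopropylidenedioxy)-3-methoxycyclohex-1-ene-1-carboxylate, trans-fused acetonide | C1=C(C(=O)OC)[C@@H](O)[C@H]2OC(C)(C)O[C@@H]2[C@@H]1OC
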